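The rate constants were set for the occasion; the rest is arithmetic.

Slowness is the question at this blackboard: which steps in the flasks below are too slow to finish in the time, and which are quick enough to count as finished?

    starting material ⇌ target (K1 = 0.86, k1 = 0.92 s⁻¹, Ea1 = 69.0 kJ mol⁻¹, ΔH1 = −35.0 kJ mol⁻¹)
    starting material ⇌ isomer of the product A (K2 = 0.065, k2 = 0.051 s⁻¹, Ea2 = 86.0 kJ mol⁻¹, ΔH2 = −60.0 kJ mol⁻¹)
    starting material ⇌ isomer of the product B (K3 = 0.72, k3 = 0.19 s⁻¹, Ea3 = 74.0 kJ mol⁻¹, ΔH3 = 10.0 kJ mol⁻¹)
    starting material → decomposition product (k4 = 9.1 × 10⁻⁴ s⁻¹, Ea4 = 83.0 kJ mol⁻¹)
    solid substrate ⇌ starting material, rate k5*(cs5 - [starting material]) while solid is left; crystals form when [starting material] > cs5 (cs5 = 0.81 mM, k5 = 9.1 s⁻¹)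
    crystals ⇌ target, rate k6*(cs6 - [target]) while solid is left; crystals form when [target] > cs6 (cs6 = 0.030 mM, k6 = 24 s⁻¹)
    (constants at 25 °C)

| setting | Thursday's | Friday's | Saturday's | Monday's |
|---|---|---|---|---|
| solid substrate | 1.0 mM | 1.0 mM | 1.0 mM | 1.0 mM |
| temperature | 55 °C |  | 25 °C | 40 °C |
| time | 30 s | 30 s | 30 s | 30 s |
| remark |  | at 25 °C until 15 s, from then on at 55 °C |  |  |

- what is said of target includes crystals
- solid substrate, crystals is a solid; its amount is given per volume of the solution
- at 25 °C the constants are as listed, elsewhere as the activation energies and enthalpies make them
- at the start none of the solid substrate is in solution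
- what has only dissolved of solid substrate counts as not reacted

- the best flask by amount of target, in percent of the solid substrate charged; "all alike" if 1.5 percentage points covers them all (Thursday's / Friday's / Saturday's / Monday's / all alike)
- amount of target at the end, in percent of the solid substrate charged, Thursday's
- amount of target at the end, in percent of the solid substrate charged, Friday's
- amount of target at the end, in percent of the solid substrate charged, Saturday's
- amount of target at the end, in percent of the solid substrate charged, Monday's

We work in fractions of the charge. Step 1 speeds up by 13 from the coldest to the hottest flask, so every other constant moves by that factor raised to its ratio of energies. Hot, this gives K1 = 0.237, K2 = 0.00711, K3 = 1.04, and a decomposition constant of 0.0194 s⁻¹.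

Crystals take up dissolved target in about 0.0417 s, far quicker than the 30 s allowed, so while crystals last, dissolved target stands at its solubility. Steps 1 to 3 then tie the rest to it: starting material stands at 12.7% of the charge in the hottest flask, and both isomers stand in proportion to that. Adding these three gives 26.0%, the floor: the fraction of the charge that stays outside target while crystals are present. In the coldest flask the floor is 6.23%.

Decomposition is slow, since 51.5 s exceeds the time even when hot. We may therefore replace the curve of starting material by its plateau, and Thursday's flask loses 7.39%.

That is the weak link: the solid goes into solution toward a solubility of 81.0% of the charge, more than the plateau, so the early curve lies above it. But the area of the excess can be had without the curve. The hot forward constant of step 1 is 11.7 s⁻¹, and material reaches crystals through starting material with the pseudo-first-order constant 3.82 s⁻¹. The excess area is then what must pass, divided by that constant, and it adds 0.376% to the loss. Thursday's flask comes to 66.3%. The same reckoning with cold constants, using 0.881 s⁻¹, gives Saturday's flask 93.6%. Friday's flask ends on the hot floor with 15.0 s of hot decomposition, and that gives 70.3%. Monday's flask we leave between Saturday's and Thursday's.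

The forecast names Saturday's as best, with 66.3% for Thursday's, 70.4% for Friday's, 93.5% for Saturday's and 85.9% for Monday's, on the ground that “target acts as a sink”.

The simulation gives Saturday's as best, with 66.4%, 70.4%, 93.5% and 86.0% in the same order.

In Thursday's flask at 30.0 s, starting material and the two isomers stand at 25.8% together, against a floor of 26.0%. In the neighbour like Friday's but charged with 0.25 mM, the floor comes to 104% of its own charge, more than the charge itself, and at 30.0 s that flask holds 0% crystals, 9.09% target and 40.1% isomer of the product B.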